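**Retrosynthetic overview**

1. The five O-methyl groups are removed last (BBr3). The C7 carbinol comes from a ketal carbon by loss of one methoxy group (SmI2). The lactate ester is cut by a Mitsunobu esterification with inversion, giving a bicyclic dienoic acid and methyl (R)-3-(3,4-dimethoxyphenyl)lactate from natural danshensu. The acrylic acid is cut by a Knoevenagel–Doebner condensation to a bicyclic enal.
2. The bicyclic enal is cut across C1–C2 and C3–C4 by a Diels–Alder reaction between methyl (E)-3,4-dimethoxycinnamate and the o-quinone monoketal obtained by oxidative dearomatization of vanillin in methanol. This copies the presumed biogenesis, in which the o-quinone of a caffeoyl unit adds a second caffeate.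
3. Enabling feature (numbering: C1 and C4 bridgeheads, C2 ester carbon, C3 aryl carbon, C5=C6 with the side chain on C6, C7 carbinol next to C1, C8 ketone next to C4): the bicyclo[2.2.2]oct-5-ene holds a cyclohexene retron C1–C2–C3–C4–C5=C6. Its ring C1–C6–C5–C4–C8–C7, with vicinal oxygens on C7 and C8 and the carbon substituent on C6, is the carbon hexagon of vanillin at the o-quinone level, and the trans C2–C3 bridge is an E-cinnamate.
4. Order of ring formation: the two benzene rings are bought; the vanillin ring is dearomatized to the cyclohexadienone (future ring C1–C6–C5–C4–C8–C7); the cycloaddition then closes, last, the saturated ring C1–C2–C3–C4–C8–C7 together with the cyclohexene ring.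
5. Stereocontrol: C1–C4 relative configuration from the endo-ester transition state; C7 by kinetic protonation of a samarium enolate; lactate centre from the chiral pool with one inversion; the bicycle is made racemic and resolved as a diastereomer after esterification.

Key step: step 1

Remark: no enantioselective variant of the cycloaddition is assumed, so the bicycle is carried as a racemate through steps 1 and 2 and its absolute configuration is fixed in step 4, where the ester formed with the enantiopure lactate is freed from its diastereomer; this separation is assumed to be feasible by preparative HPLC.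

**Route**

Step 1
Reactants: 1 vanillin (4-hydroxy-3-methoxybenzaldehyde); 2 methyl (E)-3-(3,4-dimethoxyphenyl)prop-2-enoate
Product: 4 methyl rac-(1S,2R,3S,4S)-3-(3,4-dimethoxyphenyl)-6-formyl-7,7-dimethoxy-8-oxobicyclo[2.2.2]oct-5-ene-2-carboxylate, via o-quinone monoketal 3 (not isolated)
Conditions: PhI(OAc)2 (1.05 equiv), MeOH, 0 °C; evaporation; then 2 (5 equiv), toluene, 110 °C, sealed tube
Reagents that add atoms: methanol, CO
Why: PhI(OAc)2 oxidizes the phenol of 1 and methanol is captured at the methoxy-bearing ring carbon, so the flat guaiacol ring is dearomatized to the 6,6-dimethoxycyclohexa-2,4-dienone 3, whose formyl group slows self-dimerization; on heating, 3 should react as an electron-poor 4π component with the electron-rich cinnamate 2 in an asynchronous, concerted inverse-electron-demand Diels–Alder reaction. The closest known reaction type is the thermal Diels–Alder reaction of masked o-benzoquinones, generated from 2-methoxyphenols, with styrenes and acrylates to give bicyclo[2.2.2]oct-5-en-2-ones. One suprafacial [4+2] event forms the C1–C2 and C3–C4 bonds and thereby closes both the cyclohexene ring C1–C2–C3–C4–C5–C6 and the saturated ring C1–C2–C3–C4–C8–C7, each as a six-membered carbocycle across the diene termini. C1 and C4 follow from suprafacial addition to one face of the planar dienone, the trans relation of C2 and C3 is copied from the E-alkene, and the ester at C2 should sit syn to the new C5=C6 bond (endo) with the aryl group at C3 toward the planar C8 carbonyl, because only hydrogen fits next to the dimethoxy-substituted C7 and the ester gains secondary overlap with the dienone. The step needs regioselectivity (ester-bearing carbon to the diene terminus next to the ketal), and this is secured by matched polarization: that terminus is δ to the ketone and β to the formyl group and so is the electrophilic end, while the α-carbon of 2 is its nucleophilic end owing to the 3,4-dimethoxyphenyl donor on the β-carbon; no absolute control is expected, so 4 should be racemic.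

Step 2
Reactants: 4 methyl rac-(1S,2R,3S,4S)-3-(3,4-dimethoxyphenyl)-6-formyl-7,7-dimethoxy-8-oxobicyclo[2.2.2]oct-5-ene-2-carboxylate; 5 malonic acid
Product: 6 methyl rac-(1S,2R,3S,4S)-6-[(1E)-2-carboxyethenyl]-3-(3,4-dimethoxyphenyl)-7,7-dimethoxy-8-oxobicyclo[2.2.2]oct-5-ene-2-carboxylate
Conditions: pyridine, piperidine (0.1 equiv), 80 °C
Reagents that add atoms: none
Why: Knoevenagel–Doebner condensation of the conjugated aldehyde with malonic acid and decarboxylation in the same flask should give the (E)-acid under thermodynamic control, while the C8 ketone, which lies between a bridgehead and the ketal carbon, can neither enolize nor condense.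

Step 3
Reactants: 7 sodium (2R)-3-(3,4-dihydroxyphenyl)-2-hydroxypropanoate (sodium danshensu)
Product: 8 methyl (2R)-3-(3,4-dimethoxyphenyl)-2-hydroxypropanoate
Conditions: MeI (3.5 equiv), K2CO3 (2.5 equiv), DMF, rt, argon
Reagents that add atoms: iodomethane, CI
Why: Carboxylate and phenoxide O-alkylation (Williamson-type SN2 on iodomethane) under a carbonate base that is too weak to deprotonate the secondary alcohol or the α-hydrogen, so the R centre is kept.

Step 4
Reactants: 6 methyl rac-(1S,2R,3S,4S)-6-[(1E)-2-carboxyethenyl]-3-(3,4-dimethoxyphenyl)-7,7-dimethoxy-8-oxobicyclo[2.2.2]oct-5-ene-2-carboxylate; 8 methyl (2R)-3-(3,4-dimethoxyphenyl)-2-hydroxypropanoate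
Product: 9 methyl (1S,2R,3S,4S)-3-(3,4-dimethoxyphenyl)-6-[(1E)-3-{[(2S)-3-(3,4-dimethoxyphenyl)-1-methoxy-1-oxopropan-2-yl]oxy}-3-oxoprop-1-en-1-yl]-7,7-dimethoxy-8-oxobicyclo[2.2.2]oct-5-ene-2-carboxylate
Conditions: PPh3 (1.3 equiv), DIAD (1.3 equiv), THF, 0 °C to rt; then preparative HPLC on silica
Reagents that add atoms: none
Why: Mitsunobu esterification, in which the carboxylate of 6 displaces the phosphonium-activated hydroxyl of 8 in an SN2 reaction that inverts the lactate centre from R to S, and removal of the diastereomer that contains the enantiomeric bicycle fixes the absolute configuration of C1 to C4.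

Step 5
Reactants: 9 methyl (1S,2R,3S,4S)-3-(3,4-dimethoxyphenyl)-6-[(1E)-3-{[(2S)-3-(3,4-dimethoxyphenyl)-1-methoxy-1-oxopropan-2-yl]oxy}-3-oxoprop-1-en-1-yl]-7,7-dimethoxy-8-oxobicyclo[2.2.2]oct-5-ene-2-carboxylate
Product: 10 methyl (1S,2R,3S,4S,7S)-3-(3,4-dimethoxyphenyl)-6-[(1E)-3-{[(2S)-3-(3,4-dimethoxyphenyl)-1-methoxy-1-oxopropan-2-yl]oxy}-3-oxoprop-1-en-1-yl]-7-methoxy-8-oxobicyclo[2.2.2]oct-5-ene-2-carboxylate
Conditions: SmI2 (2.2 equiv), THF–MeOH (10:1), −78 °C
Reagents that add atoms: none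
Why: Reductive cleavage of an α-alkoxy ketone (ketyl formation at C8, loss of one methoxide) should give a samarium enolate that is protonated at C7 from the open face of the C5=C6 bridge, the other face being screened by the hydrogen at C2 that points toward C7, so the remaining methoxy group ends syn to the C2–C3 bridge; the esters and the dienoate are not reduced at this temperature.

Step 6
Reactants: 10 methyl (1S,2R,3S,4S,7S)-3-(3,4-dimethoxyphenyl)-6-[(1E)-3-{[(2S)-3-(3,4-dimethoxyphenyl)-1-methoxy-1-oxopropan-2-yl]oxy}-3-oxoprop-1-en-1-yl]-7-methoxy-8-oxobicyclo[2.2.2]oct-5-ene-2-carboxylate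
Product: 11 methyl (1S,2R,3S,4S,7S)-3-(3,4-dihydroxyphenyl)-6-[(1E)-3-{[(2S)-3-(3,4-dihydroxyphenyl)-1-methoxy-1-oxopropan-2-yl]oxy}-3-oxoprop-1-en-1-yl]-7-hydroxy-8-oxobicyclo[2.2.2]oct-5-ene-2-carboxylate
Conditions: BBr3 (12 equiv), CH2Cl2, −78 °C to 0 °C; MeOH quench at −78 °C; aqueous work-up
Reagents that add atoms: none
Why: Lewis acid-mediated ether cleavage, in which bromide attacks the methyl group of each boron-complexed ether, so the four aryl ethers and the C7 ether (activated by chelation of boron between its oxygen and the C8 carbonyl) should be cleaved without touching the C7–O bond or its configuration, while the methyl esters and the acyloxy ester react far more slowly at or below 0 °C.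

**Compound list**

1 | vanillin (4-hydroxy-3-methoxybenzaldehyde) | COc1cc(C=O)ccc1O | starting material
2 | methyl (E)-3-(3,4-dimethoxyphenyl)prop-2-enoate | COC(=O)/C=C/c1ccc(OC)c(OC)c1 | starting material
3 | 3,3-dimethoxy-4-oxocyclohexa-1,5-diene-1-carbaldehyde (o-quinone monoketal) | O=CC1=CC(OC)(OC)C(=O)C=C1 | intermediate
4 | methyl rac-(1S,2R,3S,4S)-3-(3,4-dimethoxyphenyl)-6-formyl-7,7-dimethoxy-8-oxobicyclo[2.2.2]oct-5-ene-2-carboxylate (racemate; the enantiomer carried on is drawn; ester at C2 syn to C5=C6, aryl at C3 syn to the C7–C8 bridge) | COC(=O)[C@H]1[C@H]2C(C=O)=C[C@H](C(=O)C2(OC)OC)[C@@H]1c1ccc(OC)c(OC)c1 | intermediate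
5 | malonic acid | OC(=O)CC(=O)O | starting material
6 | methyl rac-(1S,2R,3S,4S)-6-[(1E)-2-carboxyethenyl]-3-(3,4-dimethoxyphenyl)-7,7-dimethoxy-8-oxobicyclo[2.2.2]oct-5-ene-2-carboxylate (racemate; the enantiomer carried on is drawn) | COC(=O)[C@H]1[C@H]2C(/C=C/C(=O)O)=C[C@H](C(=O)C2(OC)OC)[C@@H]1c1ccc(OC)c(OC)c1 | intermediate
7 | sodium (2R)-3-(3,4-dihydroxyphenyl)-2-hydroxypropanoate (sodium danshensu) | O[C@H](Cc1ccc(O)c(O)c1)C(=O)[O-].[Na+] | starting material
8 | methyl (2R)-3-(3,4-dimethoxyphenyl)-2-hydroxypropanoate | O[C@H](Cc1ccc(OC)c(OC)c1)C(=O)OC | intermediate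
9 | methyl (1S,2R,3S,4S)-3-(3,4-dimethoxyphenyl)-6-[(1E)-3-{[(2S)-3-(3,4-dimethoxyphenyl)-1-methoxy-1-oxopropan-2-yl]oxy}-3-oxoprop-1-en-1-yl]-7,7-dimethoxy-8-oxobicyclo[2.2.2]oct-5-ene-2-carboxylate | COC(=O)[C@H]1[C@H]2C(/C=C/C(=O)O[C@@H](Cc3ccc(OC)c(OC)c3)C(=O)OC)=C[C@H](C(=O)C2(OC)OC)[C@@H]1c1ccc(OC)c(OC)c1 | intermediate
10 | methyl (1S,2R,3S,4S,7S)-3-(3,4-dimethoxyphenyl)-6-[(1E)-3-{[(2S)-3-(3,4-dimethoxyphenyl)-1-methoxy-1-oxopropan-2-yl]oxy}-3-oxoprop-1-en-1-yl]-7-methoxy-8-oxobicyclo[2.2.2]oct-5-ene-2-carboxylate (methoxy at C7 syn to the C2–C3 bridge) | COC(=O)[C@H]1[C@H]2C(/C=C/C(=O)O[C@@H](Cc3ccc(OC)c(OC)c3)C(=O)OC)=C[C@H](C(=O)[C@H]2OC)[C@@H]1c1ccc(OC)c(OC)c1 | intermediate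
11 | methyl (1S,2R,3S,4S,7S)-3-(3,4-dihydroxyphenyl)-6-[(1E)-3-{[(2S)-3-(3,4-dihydroxyphenyl)-1-methoxy-1-oxopropan-2-yl]oxy}-3-oxoprop-1-en-1-yl]-7-hydroxy-8-oxobicyclo[2.2.2]oct-5-ene-2-carboxylate (CNP0304584.1) | COC(=O)[C@H]1[C@H]2C(/C=C/C(=O)O[C@@H](Cc3ccc(O)c(O)c3)C(=O)OC)=C[C@H](C(=O)[C@H]2O)[C@@H]1c1ccc(O)c(O)c1 | target

**Step count and risks**

Total step count: 6. Longest linear sequence: 5 steps (steps 1, 2, 4, 5 and 6, from vanillin).

Steps most likely to fail:

Step 1 (key step). The β-aryl acrylate may add too slowly, so that self-dimerization of dienone 3 or loss of regio- and endo-control takes over. The fallback sets out from 1 (oxidized to 3 as before) and comes back at 4. The dienophile is changed to purchased methyl (E)-3-(4-hydroxy-3-methoxyphenyl)prop-2-enoate, added only after the oxidant has been consumed. Its free para-hydroxyl makes the alkene a vinylogous phenol with a more nucleophilic α-carbon, which should speed up and further polarize the cycloaddition at lower temperature. This should give methyl rac-(1S,2R,3S,4S)-6-formyl-3-(4-hydroxy-3-methoxyphenyl)-7,7-dimethoxy-8-oxobicyclo[2.2.2]oct-5-ene-2-carboxylate F1. O-Methylation of the phenol (MeI, K2CO3, acetone) then leads to 4.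

Step 5. The reduction may run on to loss of both methoxy groups, or the product may epimerize at C7 through its enol. The fallback sets out from 9 and comes back at 11. The ketal is hydrolysed (TFA–H2O, rt) to methyl (1S,2R,3S,4S)-3-(3,4-dimethoxyphenyl)-6-[(1E)-3-{[(2S)-3-(3,4-dimethoxyphenyl)-1-methoxy-1-oxopropan-2-yl]oxy}-3-oxoprop-1-en-1-yl]-7,8-dioxobicyclo[2.2.2]oct-5-ene-2-carboxylate F2. Irreversible hydride delivery (NaBH4, 0.3 equiv, THF–MeOH, −78 °C) from the face of the C5=C6 bridge should give methyl (1S,2R,3S,4S,7S)-3-(3,4-dimethoxyphenyl)-6-[(1E)-3-{[(2S)-3-(3,4-dimethoxyphenyl)-1-methoxy-1-oxopropan-2-yl]oxy}-3-oxoprop-1-en-1-yl]-7-hydroxy-8-oxobicyclo[2.2.2]oct-5-ene-2-carboxylate F3. The regioisomeric 8-hydroxy-7-ketone, expected alongside it, is removed by chromatography and recycled by oxidation back to the diketone. Cleavage of the four aryl methyl ethers (BBr3, CH2Cl2, −78 to 0 °C) then leads to 11.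

Step 6. The aliphatic methyl ether at C7 may resist cleavage under conditions mild enough for the three ester groups, or the α-ketol may rearrange on longer exposure to the Lewis acid. The fallback sets out from 2, 5 and 8 and comes back at 11; in it the C7 oxygen is carried as a benzyl ether. Purchased 3-(benzyloxy)-4-hydroxybenzaldehyde is oxidized with PhI(OAc)2 in CH2Cl2 in the presence of benzyl alcohol to 3,3-bis(benzyloxy)-4-oxocyclohexa-1,5-diene-1-carbaldehyde F4. Heating with 2 should give methyl rac-(1S,2R,3S,4S)-7,7-bis(benzyloxy)-3-(3,4-dimethoxyphenyl)-6-formyl-8-oxobicyclo[2.2.2]oct-5-ene-2-carboxylate F5. Condensation with 5 leads to methyl rac-(1S,2R,3S,4S)-7,7-bis(benzyloxy)-6-[(1E)-2-carboxyethenyl]-3-(3,4-dimethoxyphenyl)-8-oxobicyclo[2.2.2]oct-5-ene-2-carboxylate F6. Mitsunobu esterification with 8 and separation of the diastereomers leads to methyl (1S,2R,3S,4S)-7,7-bis(benzyloxy)-3-(3,4-dimethoxyphenyl)-6-[(1E)-3-{[(2S)-3-(3,4-dimethoxyphenyl)-1-methoxy-1-oxopropan-2-yl]oxy}-3-oxoprop-1-en-1-yl]-8-oxobicyclo[2.2.2]oct-5-ene-2-carboxylate F7. SmI2 at −78 °C should give methyl (1S,2R,3S,4S,7S)-7-(benzyloxy)-3-(3,4-dimethoxyphenyl)-6-[(1E)-3-{[(2S)-3-(3,4-dimethoxyphenyl)-1-methoxy-1-oxopropan-2-yl]oxy}-3-oxoprop-1-en-1-yl]-8-oxobicyclo[2.2.2]oct-5-ene-2-carboxylate F8. BBr3 at −78 °C, which cleaves a benzyl ether far faster than an aliphatic methyl ether, followed by warming to 0 °C for the aryl ethers, then leads to 11.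

Further compounds
F1 | step 1 | methyl rac-(1S,2R,3S,4S)-6-formyl-3-(4-hydroxy-3-methoxyphenyl)-7,7-dimethoxy-8-oxobicyclo[2.2.2]oct-5-ene-2-carboxylate | COC(=O)[C@H]1[C@H]2C(C=O)=C[C@H](C(=O)C2(OC)OC)[C@@H]1c1ccc(O)c(OC)c1
F2 | step 5 | methyl (1S,2R,3S,4S)-3-(3,4-dimethoxyphenyl)-6-[(1E)-3-{[(2S)-3-(3,4-dimethoxyphenyl)-1-methoxy-1-oxopropan-2-yl]oxy}-3-oxoprop-1-en-1-yl]-7,8-dioxobicyclo[2.2.2]oct-5-ene-2-carboxylate | COC(=O)[C@H]1[C@H]2C(/C=C/C(=O)O[C@@H](Cc3ccc(OC)c(OC)c3)C(=O)OC)=C[C@H](C(=O)C2=O)[C@@H]1c1ccc(OC)c(OC)c1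
F3 | step 5 | methyl (1S,2R,3S,4S,7S)-3-(3,4-dimethoxyphenyl)-6-[(1E)-3-{[(2S)-3-(3,4-dimethoxyphenyl)-1-methoxy-1-oxopropan-2-yl]oxy}-3-oxoprop-1-en-1-yl]-7-hydroxy-8-oxobicyclo[2.2.2]oct-5-ene-2-carboxylate | COC(=O)[C@H]1[C@H]2C(/C=C/C(=O)O[C@@H](Cc3ccc(OC)c(OC)c3)C(=O)OC)=C[C@H](C(=O)[C@H]2O)[C@@H]1c1ccc(OC)c(OC)c1
F4 | step 6 | 3,3-bis(benzyloxy)-4-oxocyclohexa-1,5-diene-1-carbaldehyde | O=CC1=CC(OCc2ccccc2)(OCc2ccccc2)C(=O)C=C1
F5 | step 6 | methyl rac-(1S,2R,3S,4S)-7,7-bis(benzyloxy)-3-(3,4-dimethoxyphenyl)-6-formyl-8-oxobicyclo[2.2.2]oct-5-ene-2-carboxylate | COC(=O)[C@H]1[C@H]2C(C=O)=C[C@H](C(=O)C2(OCc3ccccc3)OCc3ccccc3)[C@@H]1c1ccc(OC)c(OC)c1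
F6 | step 6 | methyl rac-(1S,2R,3S,4S)-7,7-bis(benzyloxy)-6-[(1E)-2-carboxyethenyl]-3-(3,4-dimethoxyphenyl)-8-oxobicyclo[2.2.2]oct-5-ene-2-carboxylate | COC(=O)[C@H]1[C@H]2C(/C=C/C(=O)O)=C[C@H](C(=O)C2(OCc3ccccc3)OCc3ccccc3)[C@@H]1c1ccc(OC)c(OC)c1
F7 | step 6 | methyl (1S,2R,3S,4S)-7,7-bis(benzyloxy)-3-(3,4-dimethoxyphenyl)-6-[(1E)-3-{[(2S)-3-(3,4-dimethoxyphenyl)-1-methoxy-1-oxopropan-2-yl]oxy}-3-oxoprop-1-en-1-yl]-8-oxobicyclo[2.2.2]oct-5-ene-2-carboxylate | COC(=O)[C@H]1[C@H]2C(/C=C/C(=O)O[C@@H](Cc3ccc(OC)c(OC)c3)C(=O)OC)=C[C@H](C(=O)C2(OCc3ccccc3)OCc3ccccc3)[C@@H]1c1ccc(OC)c(OC)c1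
F8 | step 6 | methyl (1S,2R,3S,4S,7S)-7-(benzyloxy)-3-(3,4-dimethoxyphenyl)-6-[(1E)-3-{[(2S)-3-(3,4-dimethoxyphenyl)-1-methoxy-1-oxopropan-2-yl]oxy}-3-oxoprop-1-en-1-yl]-8-oxobicyclo[2.2.2]oct-5-ene-2-carboxylate | COC(=O)[C@H]1[C@H]2C(/C=C/C(=O)O[C@@H](Cc3ccc(OC)c(OC)c3)C(=O)OC)=C[C@H](C(=O)[C@H]2OCc2ccccc2)[C@@H]1c1ccc(OC)c(OC)c1
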